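The rate constants are assumed; the run is a simulation.

I counted time in one unit, the lifetime of J against its two forward exits, and these were the flasks and the questions:

    J ⇌ E (K1 = 0.84, k1 = 7.61 × 10⁻⁷ s⁻¹, Ea1 = 126 kJ mol⁻¹, ΔH1 = −9.00 kJ mol⁻¹)
    J → L (k2 = 9.52 × 10⁻⁶ s⁻¹, Ea2 = 115 kJ mol⁻¹)
    E → X (k3 = 7.88 × 10⁻⁶ s⁻¹, Ea3 = 127 kJ mol⁻¹)
    L ⇌ X (K4 = 0.291, k4 = 4.77 × 10⁻⁶ s⁻¹, Ea4 = 128 kJ mol⁻¹, ΔH4 = −36.0 kJ mol⁻¹)
    J + L → J.L (k5 = 9.41 × 10⁻⁶ M⁻¹ s⁻¹, Ea5 = 107 kJ mol⁻¹)
    (constants at 110 °C)

| flask | J | temperature | time |
|---|---|---|---|
| amber | 0.87 M | 110 °C | 20 h |
| grey | 0.87 M | 140 °C | 20 h |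
| red | 0.87 M | 125 °C | 20 h |

- a species is counted by the J in it: one J.L counts as two
- the list of constants is for 110 °C, to be carried to other temperatures by the activation energies and enthalpies
- in a conversion E counts as not yet reacted

- the flask that comes out highest in amount of L, in percent of the J charged, or "all alike" when all lie within 1.5 percentage points (amber / grey / red / all alike)
- L at the end, in percent of the J charged, amber
- L at the end, in percent of the J charged, grey
- L at the end, in percent of the J charged, red

The exits, steps 1 and 2 together, sum to 0.0370 h⁻¹ in amber, 0.146 h⁻¹ in red and 0.520 h⁻¹ in grey. For amber this made 0.740 for the clock reading, the number of J lifetimes in the run, and the same reading was 2.91 for red and 10.4 for grey. I took a reading of 1 as the crossing at which control changes hands.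

On the ladder of red, L and X relax first, with a half-life of 1.42 h, shorter than the run. J follows, with a half-life of 4.76 h by its exits, while J and E relax in 24.5 h, longer than the run, so I treated E as a one-way passage into X. Red therefore looked to me like a flask in which J has nearly finished and L holds its equilibrium share of L plus X, 84.0%, against 88.6% in grey, which is higher. That is thermodynamic control of the split between L and X.

Step 5 takes its toll on top. Its weight, its rate on the full charge over the exits, is 0.796 in amber, 0.717 in red and 0.650 in grey. Taking the balance of L against J to low order, I divided each share by one plus weight times share, which gave 52.4% for red and 56.2% for grey.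

Amber stays below the crossing, so I reckoned it under kinetic control. I took the part of the charge gone by the clock, kept the direct share of it, and counted no loss from L to X, which gave 34.2%. My highest flask was grey.

The forecast named grey too, with 34.3% for amber, 58.3% for grey and 53.3% for red, holding for red that “L and X are near equilibrium”. Its grey stands above mine.

The simulation gave grey as highest, with 34.4% for amber, 59.0% for grey and 52.9% for red, so the forecast stands. Red stopped at 5.0 h has a reading of 0.728, about amber's 0.740, and amber's reckoning gives that flask 34.6%. Red at that time held 35.2% of L and 43.3% of J, against 34.4% and 42.1% in amber at 20.0 h.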